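**Retrosynthetic overview**
1. Target ⇒ 7-O-prenyl ether: the C8–C(prenyl) bond is made last, by a light-driven [1,3] O7→C8 prenyl shift (boron-chelate-gated photo-Claisen).
2. Ring B side chain ⇒ aryl 3'-triflate + (3-methylbut-3-enyl)zinc bromide (Negishi C(sp2)–C(sp3) coupling).
3. Triflate ⇒ 7-O-prenylhesperetin ⇒ (2S)-hesperetin + prenol; the prenyl group first protects O7 and later becomes the C8 substituent.
4. No ring is formed: rings A, B and C and the C2 (S) centre are bought in (2S)-hesperetin and carried through under non-basic conditions.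

Assumption: (2S)-hesperetin is bought enantiopure (≥98% ee, checked by chiral HPLC on receipt, since some commercial lots are partly racemic).

**Step 1**
Reactants: 1 (2S)-hesperetin; 2 3-methylbut-2-en-1-ol (prenol)
Product: 3 (2S)-5-hydroxy-2-(3-hydroxy-4-methoxyphenyl)-7-[(3-methylbut-2-en-1-yl)oxy]chroman-4-one
Conditions: PPh3, DIAD (1.1 equiv each), THF, 0 → 23 °C
Reagents that add atoms: none
Why: Mitsunobu etherification, in which only the most acidic phenol (7-OH, a vinylogous acid of pKa about 7.5) is deprotonated and attacks the prenyloxyphosphonium ion by SN2, while the 3'-OH (pKa about 10) and the hydrogen-bonded 5-OH stay free and the neutral medium leaves the base-labile C2 (S) centre untouched.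

**Step 2**
Reactants: 3 (2S)-5-hydroxy-2-(3-hydroxy-4-methoxyphenyl)-7-[(3-methylbut-2-en-1-yl)oxy]chroman-4-one
Product: 4 5-[(2S)-5-hydroxy-7-[(3-methylbut-2-en-1-yl)oxy]-4-oxochroman-2-yl]-2-methoxyphenyl trifluoromethanesulfonate
Conditions: PhNTf2 (1.1 equiv), Et3N, CH2Cl2, 0 → 23 °C
Reagents that add atoms: N-phenylbis(trifluoromethanesulfonimide), O=S(=O)(N(c1ccccc1)S(=O)(=O)C(F)(F)F)C(F)(F)F
Why: Phenol triflation with a mild triflyl donor, which reacts at the only non-chelated phenol because the 5-OH is locked in a hydrogen bond to the C4 carbonyl, and cold Et3N is too weak to open the chromanone ring, so C2 stays S.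

**Step 3**
Reactants: 5 4-bromo-2-methylbut-1-ene
Product: 6 (3-methylbut-3-en-1-yl)zinc bromide (THF solution, titrated and used directly)
Conditions: Zn dust (activated), LiCl, THF, 50 °C
Reagents that add atoms: zinc, [Zn]
Why: Direct oxidative insertion of LiCl-activated zinc into the primary C–Br bond; the homoallyl/cyclopropylcarbinyl rearrangement of this reagent is degenerate, so its constitution cannot scramble.

**Step 4**
Reactants: 4 5-[(2S)-5-hydroxy-7-[(3-methylbut-2-en-1-yl)oxy]-4-oxochroman-2-yl]-2-methoxyphenyl trifluoromethanesulfonate; 6 (3-methylbut-3-en-1-yl)zinc bromide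
Product: 7 (2S)-5-hydroxy-2-[4-methoxy-3-(3-methylbut-3-en-1-yl)phenyl]-7-[(3-methylbut-2-en-1-yl)oxy]chroman-4-one
Conditions: 6 (2.5 equiv), Pd(OAc)2 (3 mol%), SPhos (6 mol%), THF, 23 → 45 °C; aq NH4Cl
Reagents that add atoms: none
Why: Negishi cross-coupling, in which zerovalent palladium bearing the bulky biarylphosphine adds to the aryl C–OTf bond and reductive elimination outruns beta-hydride elimination; the mild organozinc tolerates the ketone (one equivalent is spent on the 5-OH), the hindered prenyl ether is not expected to ionise, and no stereocentre is touched.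

**Step 5**
Reactants: 7 (2S)-5-hydroxy-2-[4-methoxy-3-(3-methylbut-3-en-1-yl)phenyl]-7-[(3-methylbut-2-en-1-yl)oxy]chroman-4-one
Product: 10 (2S)-5,7-dihydroxy-2-[4-methoxy-3-(3-methylbut-3-en-1-yl)phenyl]-8-(3-methylbut-2-en-1-yl)chroman-4-one (target), via O-prenyl diphenylboron chelate 8 (not isolated), via C8-prenyl diphenylboron chelate 9 (not isolated)
Conditions: (Ph2B)2O (0.55 equiv), 4 Å MS, PhCF3, 23 °C, 1 h; then hν (365 nm LED), degassed, 0.01 M, 0 °C; then 0.5 M aq HCl/THF, 0 → 23 °C
Reagents that add atoms: none
Why: Proposed new method: binding the 5-OH/C4=O pair as a diphenylboron chelate removes the excited-state proton transfer that normally deactivates 5-hydroxyflavanones and shifts the absorption to 365 nm, so the excited chelate can cleave its weak allylic O7–C bond to a solvent-caged aryloxyl/prenyl radical pair that recombines through the unhindered CH2 terminus at C8 (the ortho site favoured in O7-to-C allyl shifts of 7-allyloxy-5-hydroxyflavanones) and tautomerises to the phenol before mild acid releases boron; the closest known reaction is the photo-Claisen rearrangement of simple aryl allyl and prenyl ethers, not yet shown on a boron-chelated hydroxyflavanone, and C2 is not involved and stays S.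

**Compound list**
1 | (2S)-hesperetin, (2S)-5,7-dihydroxy-2-(3-hydroxy-4-methoxyphenyl)chroman-4-one | Oc1cc([C@@H]2CC(=O)c3c(O)cc(O)cc3O2)ccc1OC | starting material
2 | 3-methylbut-2-en-1-ol (prenol) | CC(C)=CCO | starting material
3 | (2S)-5-hydroxy-2-(3-hydroxy-4-methoxyphenyl)-7-[(3-methylbut-2-en-1-yl)oxy]chroman-4-one | Oc1cc([C@@H]2CC(=O)c3c(O)cc(OCC=C(C)C)cc3O2)ccc1OC | intermediate
4 | 5-[(2S)-5-hydroxy-7-[(3-methylbut-2-en-1-yl)oxy]-4-oxochroman-2-yl]-2-methoxyphenyl trifluoromethanesulfonate | O=S(=O)(Oc1cc([C@@H]2CC(=O)c3c(O)cc(OCC=C(C)C)cc3O2)ccc1OC)C(F)(F)F | intermediate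
5 | 4-bromo-2-methylbut-1-ene | C=C(C)CCBr | starting material
6 | (3-methylbut-3-en-1-yl)zinc bromide | C=C(C)CC[Zn]Br | intermediate
7 | (2S)-5-hydroxy-2-[4-methoxy-3-(3-methylbut-3-en-1-yl)phenyl]-7-[(3-methylbut-2-en-1-yl)oxy]chroman-4-one | C=C(C)CCc1cc([C@@H]2CC(=O)c3c(O)cc(OCC=C(C)C)cc3O2)ccc1OC | intermediate
8 | diphenylboron chelate of 7 (boron bound to O5 and coordinated by the C4 carbonyl oxygen; 7-O-prenyl) | C=C(C)CCc1cc([C@@H]2CC3=[O+][B-](c4ccccc4)(c4ccccc4)Oc4cc(OCC=C(C)C)cc(O2)c43)ccc1OC | intermediate
9 | diphenylboron chelate of 10 (boron bound to O5 and coordinated by the C4 carbonyl oxygen; 7-OH, 8-prenyl) | C=C(C)CCc1cc([C@@H]2CC3=[O+][B-](c4ccccc4)(c4ccccc4)Oc4cc(O)c(CC=C(C)C)c(O2)c43)ccc1OC | intermediate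
10 | (2S)-5,7-dihydroxy-2-[4-methoxy-3-(3-methylbut-3-en-1-yl)phenyl]-8-(3-methylbut-2-en-1-yl)chroman-4-one | C=C(C)CCc1cc([C@@H]2CC(=O)c3c(O)cc(O)c(CC=C(C)C)c3O2)ccc1OC | target

**Totals**
Total step count: 5. Longest linear sequence: 4 (steps 1, 2, 4 and 5; step 3 is a one-step side branch).

**Three steps most likely to fail**

Step 5 (the proposed new step). The radical pair may close at C6 instead of C8, or escape the cage to give the free 7-phenol. The ortho-prenylphenol product may also photocyclise to a chroman, and the excited chelate could epimerise C2 through the benzylic C2–O1 bond. The fallback uses known chemistry, sets out from 4 and comes back at 10. Triflate 4 is heated with magnesium silicate (MgSiO3, Florisil grade) in toluene at 90 °C, the established acid-site-promoted ground-state [1,3] shift of aryl prenyl ethers. After chromatographic removal of the C6 isomer this gives 5-[(2S)-5,7-dihydroxy-8-(3-methylbut-2-en-1-yl)-4-oxochroman-2-yl]-2-methoxyphenyl trifluoromethanesulfonate F1. F1 is then coupled with organozinc 6 (3.5 equiv, Pd(OAc)2/SPhos, THF, 45 °C) to give 10. Doing the shift before the coupling keeps the acid-sensitive 1,1-disubstituted alkene away from the solid acid.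

Step 4. The electron-rich ortho-methoxy aryl triflate may add slowly to zerovalent palladium, the prenyl ether may be ionised by zerovalent palladium, or the organozinc may be lost to the 5-OH. The fallback sets out from 4 and 5 and comes back at 7 without any organometallic reagent. It is a nickel-catalysed reductive cross-electrophile coupling (NiBr2·glyme, 4,4'-di-tert-butyl-2,2'-bipyridine, Mn powder, DMA, 40 °C). The alkyl bromide enters as a radical captured at nickel, and the rearrangement of that homoallyl radical is degenerate. This fallback makes no new compound (F0).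

Step 1. Alkylation of the 3'-OH or bis-etherification may compete, and the product may be hard to separate from the phosphine oxide. The fallback sets out from 1 and comes back at 3. It replaces the redox condensation by an acidity-gated Williamson alkylation (prenyl bromide 1.1 equiv, KHCO3, DMF, 23 °C). Hydrogencarbonate ionises only the 7-OH, so selectivity rests on phenoxide formation and not on betaine kinetics, and the base is too weak to open the chromanone ring. This fallback makes no new compound (F0).

**Further compounds**
F1 | step 5 | 5-[(2S)-5,7-dihydroxy-8-(3-methylbut-2-en-1-yl)-4-oxochroman-2-yl]-2-methoxyphenyl trifluoromethanesulfonate | O=S(=O)(Oc1cc([C@@H]2CC(=O)c3c(O)cc(O)c(CC=C(C)C)c3O2)ccc1OC)C(F)(F)F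
F0 | step 4 | none | none
F0 | step 1 | none | none
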